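The 1,3,5-trisubstituted benzene ring is disconnected at the bond between alkyl-bearing C1 and C2 (the CH between C1 and the hydroxyl carbon C3), after restoring a carboxyl on C2. The meta pattern of ring carbons C1 (alkyl), C3 (OH) and C5 (OMe) is the alternating oxygenation of a tetraketide. One carbonate-mediated aldol condensation of a 3,5,7-triketo ester joins C2 to C7, closes the carbocycle and aromatises it to a 2,4-dihydroxybenzoate. Its ester hydrogen-bonds the ortho hydroxyl, leaving the para hydroxyl free for methylation. The precursor is a benzyl triketo ester with the (R)-silyloxy stereocentre at C9 and a dioxolane-masked ketone; the benzyl ester lets the carboxyl leave later by hydrogenolysis and thermal decarboxylation.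

Key step: step 10

Assumption: the acetoxy-bearing carbon is (R) as read from the SMILES; its C–O bond is set with that configuration in step 4 and is never broken afterwards, so the (R)-3-hydroxy ester maps directly onto the target.

Step 1
Reactants: 1 5-bromopentanoyl chloride; 2 pentylmagnesium bromide
Product: 3 1-bromodecan-5-one
Conditions: Fe(acac)3 (3 mol%), THF, –78 °C, slow addition of 2
Reagents that add atoms: none
Why: Iron-catalysed acylation of a Grignard reagent, in which the acid chloride couples at –78 °C far faster than the primary bromide or the product ketone can react, so the ketone should form without over-addition.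

Step 2
Reactants: 3 1-bromodecan-5-one
Product: 4 2-(4-bromobutyl)-2-pentyl-1,3-dioxolane
Conditions: HOCH2CH2OH, p-TsOH·H2O (cat.), toluene, reflux, Dean–Stark
Reagents that add atoms: ethylene glycol, OCCO
Why: Acid-catalysed ketalisation with azeotropic removal of water masks the ketone as a dioxolane that tolerates all the carbanion chemistry ahead, while the primary bromide is inert.

Step 3
Reactants: 4 2-(4-bromobutyl)-2-pentyl-1,3-dioxolane; 5 methyl acetoacetate
Product: 6 methyl 3-oxo-8-(2-pentyl-1,3-dioxolan-2-yl)octanoate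
Conditions: 5, NaH, THF, 0 °C; n-BuLi, 0 °C; then 4, 0 °C → rt; aq. NH4Cl
Reagents that add atoms: none
Why: Weiler dianion alkylation, in which the acetoacetate dianion reacts with the primary bromide only at its more nucleophilic terminal carbon and the dioxolane is untouched by the base.

Step 4
Reactants: 6 methyl 3-oxo-8-(2-pentyl-1,3-dioxolan-2-yl)octanoate
Product: 7 methyl (R)-3-hydroxy-8-(2-pentyl-1,3-dioxolan-2-yl)octanoate
Conditions: Ru2Cl4[(R)-BINAP]2(NEt3) (0.5 mol%), H2 (50 atm), MeOH, 50 °C
Reagents that add atoms: none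
Why: Noyori asymmetric hydrogenation of a β-keto ester, in which the ester carbonyl chelates ruthenium and the (R)-BINAP ligand directs hydride to the face that gives the (R)-alcohol (the same sense as methyl acetoacetate to methyl (R)-3-hydroxybutanoate), while the amine-containing precatalyst keeps the methanol from becoming acidic enough to open the dioxolane and the remote ketal carbon is not a substrate.

Step 5
Reactants: 7 methyl (R)-3-hydroxy-8-(2-pentyl-1,3-dioxolan-2-yl)octanoate
Product: 8 methyl (R)-3-(tert-butyldimethylsilyloxy)-8-(2-pentyl-1,3-dioxolan-2-yl)octanoate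
Conditions: TBSCl, imidazole, DMF, rt
Reagents that add atoms: tert-butyldimethylsilyl chloride, CC(C)(C)[Si](C)(C)Cl
Why: Standard imidazole-promoted silylation of a secondary alcohol; the silyl ether will prevent hemiketal formation with the polycarbonyl chain and later lactonisation onto the benzoate.

Step 6
Reactants: 8 methyl (R)-3-(tert-butyldimethylsilyloxy)-8-(2-pentyl-1,3-dioxolan-2-yl)octanoate
Product: 9 (R)-3-(tert-butyldimethylsilyloxy)-8-(2-pentyl-1,3-dioxolan-2-yl)octanoic acid
Conditions: LiOH·H2O, THF/MeOH/H2O, rt; then cold 1 M HCl to pH 4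
Reagents that add atoms: lithium hydroxide, [Li+].[OH-]
Why: Saponification of an unhindered methyl ester at room temperature leaves the silyl ether and the ketal intact, and brief cold acidification only to pH 4 spares both on work-up.

Step 7
Reactants: 10 2,2,6-trimethyl-4H-1,3-dioxin-4-one
Product: 11 2,2-dimethyl-6-(2-oxopropyl)-4H-1,3-dioxin-4-one
Conditions: LiN(SiMe3)2 (2 equiv), THF, –78 °C; then AcCl, –78 → –20 °C; aq. NH4Cl
Reagents that add atoms: acetyl chloride, CC(=O)Cl
Why: Deprotonation of the 6-methyl group gives the vinylogous lithium enolate, which is C-acylated at that carbon by acetyl chloride (crossed Claisen-type acylation), the second equivalent of base absorbing the more acidic product.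

Step 8
Reactants: 9 (R)-3-(tert-butyldimethylsilyloxy)-8-(2-pentyl-1,3-dioxolan-2-yl)octanoic acid; 11 2,2-dimethyl-6-(2-oxopropyl)-4H-1,3-dioxin-4-one
Product: 13 6-[(6R)-6-(tert-butyldimethylsilyloxy)-2,4-dioxo-11-(2-pentyl-1,3-dioxolan-2-yl)undecyl]-2,2-dimethyl-4H-1,3-dioxin-4-one, via acyl imidazolide 12 (not isolated)
Conditions: 9, CDI, THF, rt, N2 sparge; added to 11 (2.5 equiv) + LiN(i-Pr)2 (5 equiv), THF, –78 → –40 °C; aq. NH4Cl
Reagents that add atoms: none
Why: CDI activates the acid without generating HCl, and the dianion of 11 is acylated at its terminal, more reactive carbon (Claisen-type C-acylation of a 1,3-dicarbonyl dianion), the product being protected in the flask as its diketone enolate; the excess dianion absorbs the imidazole N–H that is released.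

Step 9
Reactants: 13 6-[(6R)-6-(tert-butyldimethylsilyloxy)-2,4-dioxo-11-(2-pentyl-1,3-dioxolan-2-yl)undecyl]-2,2-dimethyl-4H-1,3-dioxin-4-one
Product: 15 benzyl (R)-9-(tert-butyldimethylsilyloxy)-3,5,7-trioxo-14-(2-pentyl-1,3-dioxolan-2-yl)tetradecanoate, via acylketene 14 (not isolated)
Conditions: BnOH (1.5 equiv), toluene, 110 °C; concentrate, use crude
Reagents that add atoms: benzyl alcohol, OCc1ccccc1
Why: Thermal retro-hetero-Diels–Alder fragmentation of the dioxinone expels acetone to give an acylketene, which benzyl alcohol should trap faster than the enol oxygen can close to a pyrone, giving the β-keto ester terminus under neutral conditions.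

Step 10
Reactants: 15 benzyl (R)-9-(tert-butyldimethylsilyloxy)-3,5,7-trioxo-14-(2-pentyl-1,3-dioxolan-2-yl)tetradecanoate
Product: 17 benzyl 2,4-dihydroxy-6-[(R)-2-(tert-butyldimethylsilyloxy)-7-(2-pentyl-1,3-dioxolan-2-yl)heptyl]benzoate, via cyclic aldol adduct 16 (not isolated)
Conditions: K2CO3, i-PrOH/CH2Cl2, rt; then AcOH, rt (to 40 °C if 16 persists)
Reagents that add atoms: none
Why: Carbonate deprotonates C2, the most acidic carbon (between the ester and the C3 ketone), and this enolate adds to the C7 ketone to form the C2–C7 bond; the β-hydroxy ketone 16 then loses water (E1cB, completed by the weak acid) and the C3 and C5 carbonyls enolise to give the benzene ring. The closest known reaction type is the biomimetic aldol cyclisation–aromatisation of 3,5,7-triketo esters to resorcylate esters. The six-membered carbocycle closes in a 6-(enolendo)-exo-trig mode with respect to the C2=C3 enolate, which is geometrically favourable. No stereocentre is created, and the C9 centre should be untouched because C8 is much less acidic than C2, C4 and C6, so neither epimerisation nor β-elimination of the silyloxy group is expected with carbonate. The step needs selectivity for the C2→C7 aldol over the C6→C1 Claisen closure, the C8→C3 aldol and O-cyclisation to pyranones; a weak base in an alcohol at room temperature favours the aldol mode, the ester is a poorer electrophile than the C7 ketone, and C8 is only singly activated. The benzyl ester should not exchange in i-PrOH, and the dioxolane and silyl ether tolerate both carbonate and acetic acid.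

Step 11
Reactants: 17 benzyl 2,4-dihydroxy-6-[(R)-2-(tert-butyldimethylsilyloxy)-7-(2-pentyl-1,3-dioxolan-2-yl)heptyl]benzoate
Product: 18 benzyl 2-hydroxy-4-methoxy-6-[(R)-2-(tert-butyldimethylsilyloxy)-7-(2-pentyl-1,3-dioxolan-2-yl)heptyl]benzoate
Conditions: MeI (1.1 equiv), K2CO3 (1.1 equiv), acetone, rt
Reagents that add atoms: iodomethane, CI
Why: Williamson O-methylation in which the 2-hydroxyl is held in a hydrogen bond to the ester carbonyl and is less acidic and less nucleophilic, so with one equivalent of reagent only the 4-phenoxide should be alkylated.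

Step 12
Reactants: 18 benzyl 2-hydroxy-4-methoxy-6-[(R)-2-(tert-butyldimethylsilyloxy)-7-(2-pentyl-1,3-dioxolan-2-yl)heptyl]benzoate
Product: 20 3-[(R)-2-(tert-butyldimethylsilyloxy)-7-(2-pentyl-1,3-dioxolan-2-yl)heptyl]-5-methoxyphenol, via salicylic acid 19 (not isolated)
Conditions: H2 (1 atm), Pd/C, EtOAc, rt; filter, concentrate; then DMF, 120 °C
Reagents that add atoms: none
Why: Hydrogenolysis cleaves the benzyl C–O bond under neutral conditions regardless of the steric shielding of the di-ortho-substituted carboxyl, and the electron-rich acid (ortho-OH, para-OMe, ortho-alkyl) should then undergo thermal protodecarboxylation through ipso protonation as orsellinic-type acids do, the silyl ether being kept on so that no dihydroisocoumarin lactone can form.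

Step 13
Reactants: 20 3-[(R)-2-(tert-butyldimethylsilyloxy)-7-(2-pentyl-1,3-dioxolan-2-yl)heptyl]-5-methoxyphenol
Product: 21 (R)-12-hydroxy-13-(3-hydroxy-5-methoxyphenyl)tridecan-6-one
Conditions: 2 M aq. HCl/THF (1:2), rt → 40 °C
Reagents that add atoms: water, O
Why: Aqueous acid hydrolyses the dioxolane and cleaves the secondary silyl ether in one operation without breaking the C–O bond at the stereocentre, and the freed hydroxyl and ketone are too far apart (an eight-membered hemiketal) to interact.

Step 14
Reactants: 21 (R)-12-hydroxy-13-(3-hydroxy-5-methoxyphenyl)tridecan-6-one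
Product: 22 (R)-1-(3-acetoxy-5-methoxyphenyl)-8-oxotridecan-2-yl acetate
Conditions: Ac2O, pyridine, DMAP (cat.), CH2Cl2, rt
Reagents that add atoms: acetic anhydride, CC(=O)OC(C)=O
Why: Exhaustive nucleophile-catalysed acetylation of the secondary alcohol and the phenol, with retention at the stereocentre and an inert ketone.

Step 15
Reactants: 22 (R)-1-(3-acetoxy-5-methoxyphenyl)-8-oxotridecan-2-yl acetate
Product: 23 (R)-1-(3-hydroxy-5-methoxyphenyl)-8-oxotridecan-2-yl acetate (CNP0302149.1)
Conditions: NH4OAc, MeOH/H2O (4:1), rt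
Reagents that add atoms: none
Why: Chemoselective transesterification in which the aryl acetate, with its far better phenoxide leaving group, is methanolysed under near-neutral conditions that should leave the secondary alkyl acetate and the ketone untouched.

Compound list
1 | 5-bromopentanoyl chloride | O=C(Cl)CCCCBr | starting material
2 | pentylmagnesium bromide | CCCCC[Mg]Br | starting material
3 | 1-bromodecan-5-one | CCCCCC(=O)CCCCBr | intermediate
4 | 2-(4-bromobutyl)-2-pentyl-1,3-dioxolane | CCCCCC1(CCCCBr)OCCO1 | intermediate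
5 | methyl acetoacetate | COC(=O)CC(C)=O | starting material
6 | methyl 3-oxo-8-(2-pentyl-1,3-dioxolan-2-yl)octanoate | COC(=O)CC(=O)CCCCCC1(CCCCC)OCCO1 | intermediate
7 | methyl (R)-3-hydroxy-8-(2-pentyl-1,3-dioxolan-2-yl)octanoate | COC(=O)C[C@@H](CCCCCC1(CCCCC)OCCO1)O | intermediate
8 | methyl (R)-3-(tert-butyldimethylsilyloxy)-8-(2-pentyl-1,3-dioxolan-2-yl)octanoate | COC(=O)C[C@@H](CCCCCC1(CCCCC)OCCO1)O[Si](C)(C)C(C)(C)C | intermediate
9 | (R)-3-(tert-butyldimethylsilyloxy)-8-(2-pentyl-1,3-dioxolan-2-yl)octanoic acid | OC(=O)C[C@@H](CCCCCC1(CCCCC)OCCO1)O[Si](C)(C)C(C)(C)C | intermediate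
10 | 2,2,6-trimethyl-4H-1,3-dioxin-4-one | CC1=CC(=O)OC(C)(C)O1 | starting material
11 | 2,2-dimethyl-6-(2-oxopropyl)-4H-1,3-dioxin-4-one | CC(=O)CC1=CC(=O)OC(C)(C)O1 | intermediate
12 | 1-[(R)-3-(tert-butyldimethylsilyloxy)-8-(2-pentyl-1,3-dioxolan-2-yl)octanoyl]imidazole (acyl imidazolide, formed in the flask) | O=C(C[C@@H](CCCCCC1(CCCCC)OCCO1)O[Si](C)(C)C(C)(C)C)n1ccnc1 | intermediate
13 | 6-[(6R)-6-(tert-butyldimethylsilyloxy)-2,4-dioxo-11-(2-pentyl-1,3-dioxolan-2-yl)undecyl]-2,2-dimethyl-4H-1,3-dioxin-4-one (drawn as the diketo tautomer) | CC1(C)OC(=O)C=C(CC(=O)CC(=O)C[C@@H](CCCCCC2(CCCCC)OCCO2)O[Si](C)(C)C(C)(C)C)O1 | intermediate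
14 | (9R)-9-(tert-butyldimethylsilyloxy)-14-(2-pentyl-1,3-dioxolan-2-yl)-3,5,7-trioxotetradec-1-en-1-one (acylketene, formed in the flask) | O=C=CC(=O)CC(=O)CC(=O)C[C@@H](CCCCCC1(CCCCC)OCCO1)O[Si](C)(C)C(C)(C)C | intermediate
15 | benzyl (R)-9-(tert-butyldimethylsilyloxy)-3,5,7-trioxo-14-(2-pentyl-1,3-dioxolan-2-yl)tetradecanoate (key-step precursor, drawn as the triketo tautomer) | O=C(OCc1ccccc1)CC(=O)CC(=O)CC(=O)C[C@@H](CCCCCC1(CCCCC)OCCO1)O[Si](C)(C)C(C)(C)C | intermediate
16 | benzyl 2-[(R)-2-(tert-butyldimethylsilyloxy)-7-(2-pentyl-1,3-dioxolan-2-yl)heptyl]-2-hydroxy-4,6-dioxocyclohexane-1-carboxylate (cyclic aldol adduct, mixture at the two transient ring centres, formed in the flask) | O=C(OCc1ccccc1)C1C(=O)CC(=O)CC1(O)C[C@@H](CCCCCC2(CCCCC)OCCO2)O[Si](C)(C)C(C)(C)C | intermediate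
17 | benzyl 2,4-dihydroxy-6-[(R)-2-(tert-butyldimethylsilyloxy)-7-(2-pentyl-1,3-dioxolan-2-yl)heptyl]benzoate (key-step product) | O=C(OCc1ccccc1)c1c(O)cc(O)cc1C[C@@H](CCCCCC2(CCCCC)OCCO2)O[Si](C)(C)C(C)(C)C | intermediate
18 | benzyl 2-hydroxy-4-methoxy-6-[(R)-2-(tert-butyldimethylsilyloxy)-7-(2-pentyl-1,3-dioxolan-2-yl)heptyl]benzoate | O=C(OCc1ccccc1)c1c(O)cc(OC)cc1C[C@@H](CCCCCC2(CCCCC)OCCO2)O[Si](C)(C)C(C)(C)C | intermediate
19 | 2-hydroxy-4-methoxy-6-[(R)-2-(tert-butyldimethylsilyloxy)-7-(2-pentyl-1,3-dioxolan-2-yl)heptyl]benzoic acid (formed in the flask) | OC(=O)c1c(O)cc(OC)cc1C[C@@H](CCCCCC2(CCCCC)OCCO2)O[Si](C)(C)C(C)(C)C | intermediate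
20 | 3-[(R)-2-(tert-butyldimethylsilyloxy)-7-(2-pentyl-1,3-dioxolan-2-yl)heptyl]-5-methoxyphenol | COc1cc(O)cc(C[C@@H](CCCCCC2(CCCCC)OCCO2)O[Si](C)(C)C(C)(C)C)c1 | intermediate
21 | (R)-12-hydroxy-13-(3-hydroxy-5-methoxyphenyl)tridecan-6-one | COc1cc(O)cc(C[C@@H](CCCCCC(=O)CCCCC)O)c1 | intermediate
22 | (R)-1-(3-acetoxy-5-methoxyphenyl)-8-oxotridecan-2-yl acetate | COc1cc(OC(C)=O)cc(C[C@@H](CCCCCC(=O)CCCCC)OC(C)=O)c1 | intermediate
23 | (R)-1-(3-hydroxy-5-methoxyphenyl)-8-oxotridecan-2-yl acetate (CNP0302149.1) | CCCCCC(=O)CCCCC[C@H](Cc1cc(O)cc(OC)c1)OC(C)=O | target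

Total step count: 15. Longest linear sequence: 14 (steps 1–6 and 8–15); step 7 is a one-step branch.

Steps most likely to fail

Step 10. The chain may cyclise through the wrong atoms (Claisen attack of C6 on the ester carbonyl, or oxygen closure to a pyranone), or the sequence may stall before dehydration. The fallback sets out from 13 and comes back at 18; it closes the ring one stage earlier, while the ester is still masked in the dioxinone, so that neither a free ester nor a ketene is present. Treating 13 with NEt3 in CH2Cl2 at rt should add the dioxinone ring carbon C5 (as the vinylogous enolate) to the distal ketone and dehydrate to 7-hydroxy-2,2-dimethyl-5-[(R)-2-(tert-butyldimethylsilyloxy)-7-(2-pentyl-1,3-dioxolan-2-yl)heptyl]-4H-1,3-benzodioxin-4-one F1. Its only free hydroxyl is methylated (MeI, K2CO3, acetone) to give 7-methoxy-2,2-dimethyl-5-[(R)-2-(tert-butyldimethylsilyloxy)-7-(2-pentyl-1,3-dioxolan-2-yl)heptyl]-4H-1,3-benzodioxin-4-one F2. Sodium benzyloxide (BnOH, NaH, THF, 0 °C → rt) then opens the benzodioxinone with loss of acetone to give 18, which continues with step 12.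

Step 8. Proton transfer from the α-methylene of the acyl imidazolide to the strongly basic dianion may outrun C-acylation, followed by loss of silanolate, or acylation may occur on oxygen. The fallback sets out from 8 and comes back at 13; it replaces the acylation by an aldol addition and an oxidation. Reduction of 8 with i-Bu2AlH (CH2Cl2, –78 °C) should stop at (R)-3-(tert-butyldimethylsilyloxy)-8-(2-pentyl-1,3-dioxolan-2-yl)octanal F3. The dianion of 11 (LiN(i-Pr)2, THF, –78 °C) adds through its terminal carbon to this aldehyde to give 6-[(6R)-6-(tert-butyldimethylsilyloxy)-4-hydroxy-2-oxo-11-(2-pentyl-1,3-dioxolan-2-yl)undecyl]-2,2-dimethyl-4H-1,3-dioxin-4-one F4, as an inconsequential mixture of epimers at the new carbinol. Dess–Martin periodinane (NaHCO3, CH2Cl2, rt) oxidises the β-hydroxy ketone to the diketone 13.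

Step 4. The dioxolane may be exchanged or lost if the methanolic hydrogenation medium turns acidic, and the enantioselectivity may be eroded. The fallback sets out from 4 and comes back at 9; it takes the stereocentre from the chiral pool instead of creating it. Commercial ethyl (S)-4-chloro-3-hydroxybutanoate is closed with Ag2O (DME, 60 °C) to ethyl (S)-3,4-epoxybutanoate F5. Bromide 4 is converted with Mg in THF into [4-(2-pentyl-1,3-dioxolan-2-yl)butyl]magnesium bromide F6. With CuI (cat.) at –30 °C this opens the epoxide at its terminal carbon to give ethyl (R)-3-hydroxy-8-(2-pentyl-1,3-dioxolan-2-yl)octanoate F7; the C–O bond at the stereocentre is untouched and the descriptor changes only through the priority rules. Silylation (TBSCl, imidazole, DMF) gives ethyl (R)-3-(tert-butyldimethylsilyloxy)-8-(2-pentyl-1,3-dioxolan-2-yl)octanoate F8, and saponification as in step 6 gives 9.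

Further compounds
F1 | step 10 | 7-hydroxy-2,2-dimethyl-5-[(R)-2-(tert-butyldimethylsilyloxy)-7-(2-pentyl-1,3-dioxolan-2-yl)heptyl]-4H-1,3-benzodioxin-4-one | CC1(C)OC(=O)c2c(C[C@@H](CCCCCC3(CCCCC)OCCO3)O[Si](C)(C)C(C)(C)C)cc(O)cc2O1
F2 | step 10 | 7-methoxy-2,2-dimethyl-5-[(R)-2-(tert-butyldimethylsilyloxy)-7-(2-pentyl-1,3-dioxolan-2-yl)heptyl]-4H-1,3-benzodioxin-4-one | CC1(C)OC(=O)c2c(C[C@@H](CCCCCC3(CCCCC)OCCO3)O[Si](C)(C)C(C)(C)C)cc(OC)cc2O1
F3 | step 8 | (R)-3-(tert-butyldimethylsilyloxy)-8-(2-pentyl-1,3-dioxolan-2-yl)octanal | O=CC[C@@H](CCCCCC1(CCCCC)OCCO1)O[Si](C)(C)C(C)(C)C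
F4 | step 8 | 6-[(6R)-6-(tert-butyldimethylsilyloxy)-4-hydroxy-2-oxo-11-(2-pentyl-1,3-dioxolan-2-yl)undecyl]-2,2-dimethyl-4H-1,3-dioxin-4-one | CC1(C)OC(=O)C=C(CC(=O)CC(O)C[C@@H](CCCCCC2(CCCCC)OCCO2)O[Si](C)(C)C(C)(C)C)O1
F5 | step 4 | ethyl (S)-3,4-epoxybutanoate | CCOC(=O)C[C@H]1CO1
F6 | step 4 | [4-(2-pentyl-1,3-dioxolan-2-yl)butyl]magnesium bromide | Br[Mg]CCCCC1(CCCCC)OCCO1
F7 | step 4 | ethyl (R)-3-hydroxy-8-(2-pentyl-1,3-dioxolan-2-yl)octanoate | CCOC(=O)C[C@@H](CCCCCC1(CCCCC)OCCO1)O
F8 | step 4 | ethyl (R)-3-(tert-butyldimethylsilyloxy)-8-(2-pentyl-1,3-dioxolan-2-yl)octanoate | CCOC(=O)C[C@@H](CCCCCC1(CCCCC)OCCO1)O[Si](C)(C)C(C)(C)C
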